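Slowness shows as a long time constant, and the time constant to read here is that of the passage of the target into its isomer, which the earlier readings can time.

| flask | starting material | reagent in the second phase | temperature | remark | time | volume of the second phase over the first |
|---|---|---|---|---|---|---|
| red | 5 mM | 20 mM | 20 °C | run made earlier |  |  |
| grey | 7.5 mM | 20 mM | 38 °C | run made earlier |  |  |
| amber | 10 mM | 30 mM | 20 °C | run made earlier |  |  |
| south | 10 mM | 20.0 mM | 25 °C |  | 4.0 min | 1.0 |
| north-west | 10 mM | 20.0 mM | 50 °C |  | 4.0 min | 1.0 |

- red (time / min: target / %, starting material / %): 0.833: 4.9, 95.9; 1.50: 7.7, 92.4; 2.50: 17.0, 82.9; 3.00: 18.5, 79.1; 4.00: 26.8, 69.0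
- grey (time / s: target / %, starting material / %): 25.0: 1.4, 95.9; 50.0: 6.5, 91.6; 80.0: 14.6, 82.5; 90.0: 15.8, 81.4; 120: 18.9, 72.2
- amber (time / min: target / %, starting material / %): 0.333: 2.0, 99.3; 1.00: 5.7, 92.5; 2.00: 18.3, 81.1; 3.00: 29.7, 67.0; 4.00: 35.5, 60.5

(readings scatter by 1 percentage point)

- in the second phase: reagent in the second phase; everything else is in the first
- charges count per volume of the first phase; a concentration in a rate is the amount of a species over the volume of its own phase; every rate counts per litre of the first phase
- the earlier runs hold the two phases in the same ratio of volumes as the flask asked about

1. which of the two there is more of at the end, south (target / isomer of the product)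
2. which of the two there is more of at the end, north-west (target / isomer of the product)
3. how much target is there at the end, in percent of the starting material charged: south
4. how much target is there at the end, in percent of the starting material charged: north-west

No column shows the isomer, so it is read as the gap left by starting material and target. Here the target is taken to rise about linearly and to decay first-order into the isomer. The gap then equals the triangle under the target curve divided by τ, the time constant of that decay.

Row by row, using each last reading, red gives a gap of 4.20% and τ = 12.8 min. Amber at the same temperature gives 4.00% and 17.7 min. Each reading in gaps that small carries a scatter of 1 percentage point, so the mean of the two, 15.3 min, is used. Grey gives 8.90% and 2.12 min, and this ageing time τ of the target shortens with an activation energy of 83.1 kJ/mol. My reckoning therefore puts τ at 8.61 min in south and 0.644 min in north-west.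

The feed f, starting material consumed per minute as a share of the charge and taken as constant over a run, comes from the runs at the same reagent charge. Red gives 0.0775 /min and grey 0.139 /min, which interpolate to 0.0918 /min for south and extrapolate to 0.198 /min for north-west.

In this picture the target is f·t at short times and levels at f·τ at long times; the two ends join as f·τ·(1 − exp(−t/τ)). South, with its time shorter than τ, is reckoned to reach 29.4%, with target leading. North-west runs 6.21 time constants and is reckoned to level at 12.7%, and the remainder of the reckoned feed, 66.4%, puts the isomer ahead.

The forecast agrees on south with target at 30% but differs on north-west with target at 33%, noting that “Isomer share rises with temperature”.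

The flask gives 29.3% of target in south and 15.5% in north-west, where the isomer stands at 49.0%.

    reagent in the reaction phase ⇌ reagent in the second phase, rate k1*([reagent in the reaction phase] - [reagent in the second phase]/K1) per volume of the first phase (partition coefficient = 0.450, kL = 0.370 /min)
    starting material + reagent in the reaction phase ⇌ target (K = 1400 /M, k = 11.0 /M/min, Ea = 38.0 kJ/mol, ΔH = −58.0 kJ/mol)
    target ⇌ isomer of the product (K = 3.40, k = 0.0880 /min, Ea = 95.0 kJ/mol, ΔH = 11.0 kJ/mol)
    (constants at 25 °C)

With τ = 0.644 min, north-west is 3.11 time constants along at 2.00 min, with 14.7% of target, and holds 15.5% at 4.00 min. A reading of south at 10 min, with τ = 8.61 min and a mean feed from its 64.8% of starting material consumed, reckons to 38.3% of target, and that flask holds 41.9%.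

(Readings and results are calculated with constants of no real substance, and the scatter is random.)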